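**Assumptions:** the target has no stereocentre and no stable axis of chirality, so there is no enantiomer to control. 5-Propylresorcinol (divarinol) is taken as a commercial bulk intermediate.

**Retrosynthetic overview**
1. Target 8 is cut at the aryl C3–O bond of the lower ring: divarinic acid 2 (C3–H) plus an electrophilic aroyloxy donor, the diaroyl peroxide 6.
2. Peroxide 6 comes from 2,4-dimethoxy-6-propylbenzoic acid 4 and hydrogen peroxide.
3. Acid 4 comes from 2 by exhaustive O-methylation and saponification, so both halves derive from 2.
4. Acid 2 comes from 5-propylresorcinol 1 by ortho-carboxylation.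
5. No ring is formed; both benzene rings are bought in 1.

**Route**

Step 1
Reactants: 1 5-propylbenzene-1,3-diol (divarinol)
Product: 2 2,4-dihydroxy-6-propylbenzoic acid (divarinic acid)
Conditions: methyl magnesium carbonate (2 M in DMF, 5 equiv), 120 °C, 3 h, N2; then cold 2 M HCl
Reagents that add atoms: methyl magnesium carbonate, COC(=O)O[Mg]OC (supplies CO2)
Why: Stiles carboxylation (Kolbe–Schmitt type), in which the magnesium phenoxide is C-carboxylated ortho to one OH and para to the other and the product is held as a magnesium salicylate chelate, as is done for the homologous 5-alkylresorcinols.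

Step 2
Reactants: 2 2,4-dihydroxy-6-propylbenzoic acid
Product: 4 2,4-dimethoxy-6-propylbenzoic acid, via methyl 2,4-dimethoxy-6-propylbenzoate 3 (not isolated)
Conditions: Me2SO4 (3.5 equiv), K2CO3, acetone, reflux; filter, evaporate; then KOH, DMSO/H2O, 90 °C; cold HCl to pH 2
Reagents that add atoms: dimethyl sulfate, COS(=O)(=O)OC; potassium hydroxide, [K+].[OH-] (oxygen of the CO2H)
Why: Williamson O-methylation of both phenols and the carboxylate (excess reagent at reflux also methylates the chelated 2-OH), then saponification of the hindered ester in aqueous DMSO, which also destroys excess dimethyl sulfate.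

Step 3
Reactants: 4 2,4-dimethoxy-6-propylbenzoic acid
Product: 6 bis(2,4-dimethoxy-6-propylbenzoyl) peroxide, via 2,4-dimethoxy-6-propylbenzoyl chloride 5 (not isolated)
Conditions: (COCl)2, cat. DMF, CH2Cl2, 0 °C to rt; evaporate; then urea·H2O2 (0.5 equiv), pyridine, CH2Cl2, −10 to 0 °C; cold aqueous wash, kept in solution below 10 °C and titrated
Reagents that add atoms: oxalyl chloride, ClC(=O)C(Cl)=O (Cl of 5 only); urea–hydrogen peroxide, NC(N)=O.OO (the O–O unit)
Why: Acid chloride formation through the Vilsmeier chloride, then double acylation of hydrogen peroxide (the standard diaroyl peroxide synthesis), where the α-effect nucleophile HOO– reaches the hindered acyl carbon under anhydrous conditions.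

Step 4
Reactants: 2 2,4-dihydroxy-6-propylbenzoic acid (1.5 equiv); 6 bis(2,4-dimethoxy-6-propylbenzoyl) peroxide (1.0 equiv)
Product: 8 3-[(2,4-dimethoxy-6-propylbenzoyl)oxy]-2,4-dihydroxy-6-propylbenzoic acid (target), via cyclohexadienone tautomer 7 (not isolated)
Conditions: CHCl3 (EtOH-free), Ar, dark, 0 to 23 °C, 48 h; no base at any stage; SiO2 chromatography (EtOAc/hexane/AcOH)
Reagents that add atoms: none
Why: Proposed new method: hydrogen-bond-directed electrophilic C–H aroyloxylation of an unprotected β-resorcylic acid, in which C3 attacks a peroxidic oxygen of 6 while a flanking OH passes its proton to the leaving carboxylate, giving dienone 7, which tautomerises to 8. The two ortho substituents of the aroyl group block attack at C=O, so only the O–O bond is open, and they twist the carboxyl out of conjugation, so the carboxylate stays a good leaving group. C3 is favoured because it is ortho to both OH groups and can be reached from either, whereas C5 can be reached only from the 4-OH and C1 is blocked. The closest known reaction is the ortho-benzoyloxylation of simple phenols with dibenzoyl peroxide (related: phthaloyl peroxide arene oxidation). No stereocentre is formed in 8, and the hindered ester resists acyl migration under these neutral conditions.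

**Compound list**
1 | 5-propylbenzene-1,3-diol (divarinol) | CCCc1cc(O)cc(O)c1 | starting material
2 | 2,4-dihydroxy-6-propylbenzoic acid (divarinic acid) | CCCc1cc(O)cc(O)c1C(=O)O | intermediate
3 | methyl 2,4-dimethoxy-6-propylbenzoate | CCCc1cc(OC)cc(OC)c1C(=O)OC | intermediate (not isolated)
4 | 2,4-dimethoxy-6-propylbenzoic acid | CCCc1cc(OC)cc(OC)c1C(=O)O | intermediate
5 | 2,4-dimethoxy-6-propylbenzoyl chloride | CCCc1cc(OC)cc(OC)c1C(Cl)=O | intermediate (not isolated)
6 | bis(2,4-dimethoxy-6-propylbenzoyl) peroxide | CCCc1cc(OC)cc(OC)c1C(=O)OOC(=O)c1c(CCC)cc(OC)cc1OC | intermediate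
7 | 3-[(2,4-dimethoxy-6-propylbenzoyl)oxy]-2-hydroxy-4-oxo-6-propylcyclohexa-1,5-diene-1-carboxylic acid (racemic, transient) | CCCC1=CC(=O)C(OC(=O)c2c(CCC)cc(OC)cc2OC)C(O)=C1C(=O)O | intermediate (not isolated)
8 | 3-[(2,4-dimethoxy-6-propylbenzoyl)oxy]-2,4-dihydroxy-6-propylbenzoic acid | CCCc1cc(OC)cc(OC)c1C(=O)Oc1c(O)cc(CCC)c(C(=O)O)c1O | target

**Totals**
Total step count: 4. Longest linear sequence: 4 (1 → 2 → 4 → 6 → 8); compound 2 is used twice.

**Three steps most likely to fail**

Step 4 (new C–H aroyloxylation): the risks are attack at C5, double aroyloxylation, and thermal decay of 6 before it reacts. The fallback uses known chemistry, sets out from 2 (with 4 as the acid partner) and comes back at 8. Acid 2 is benzylated twice with BnBr and K2CO3 in DMF, the chelated 2-OH staying free, to give benzyl 4-(benzyloxy)-2-hydroxy-6-propylbenzoate F1. Magnesium-mediated ortho-formylation (MgCl2, Et3N, paraformaldehyde, MeCN, reflux) can only reach C3, the one open position ortho to the free phenol, and gives benzyl 4-(benzyloxy)-3-formyl-2-hydroxy-6-propylbenzoate F2. Dakin oxidation (H2O2, cat. (PhSe)2, CH2Cl2, then aqueous NaHCO3) gives benzyl 4-(benzyloxy)-2,3-dihydroxy-6-propylbenzoate F3. Esterification with 4 through the mixed trifluoroacetic anhydride (TFAA, toluene, rt) takes place at the 3-OH, because the 2-OH is tied up in the hydrogen bond to the ester, and gives benzyl 4-(benzyloxy)-3-[(2,4-dimethoxy-6-propylbenzoyl)oxy]-2-hydroxy-6-propylbenzoate F4. Hydrogenolysis (H2, Pd/C, EtOAc) removes both benzyl groups and gives 8.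

Step 3 (peroxide formation): the electron-rich, di-ortho-substituted peroxide may rearrange by carboxy inversion or homolyse on work-up. The fallback sets out from 4 and comes back at 8, replacing the peroxide by an iodine(III) carrier of the same aroyloxy group. Two equivalents of 4 are exchanged onto (diacetoxyiodo)benzene in chlorobenzene at 45 °C under reduced pressure (to strip acetic acid), giving [bis(2,4-dimethoxy-6-propylbenzoyloxy)-λ3-iodanyl]benzene F5. F5 then oxidises 2 (CH2Cl2, −20 °C to rt) by phenol exchange at iodine and ortho delivery of the carboxylate ligand, giving 8. This coupling is itself untested on this substrate, and para attack with decarboxylation is its main hazard.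

Step 1 (carboxylation): the risks are carboxylation between the two OH groups, low conversion, and decarboxylation on acidic work-up. The fallback sets out from 1 and comes back at 2. Vilsmeier–Haack formylation (POCl3, DMF, 0 °C to rt, then aqueous hydrolysis) goes para to one OH and gives 2,4-dihydroxy-6-propylbenzaldehyde F6. Lindgren–Pinnick oxidation (NaClO2, NaH2PO4, sulfamic acid as hypochlorite scavenger, aqueous dioxane, 0 °C) gives 2.

**Further compounds**
F1 | step 4 | benzyl 4-(benzyloxy)-2-hydroxy-6-propylbenzoate | CCCc1cc(OCc2ccccc2)cc(O)c1C(=O)OCc1ccccc1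
F2 | step 4 | benzyl 4-(benzyloxy)-3-formyl-2-hydroxy-6-propylbenzoate | CCCc1cc(OCc2ccccc2)c(C=O)c(O)c1C(=O)OCc1ccccc1
F3 | step 4 | benzyl 4-(benzyloxy)-2,3-dihydroxy-6-propylbenzoate | CCCc1cc(OCc2ccccc2)c(O)c(O)c1C(=O)OCc1ccccc1
F4 | step 4 | benzyl 4-(benzyloxy)-3-[(2,4-dimethoxy-6-propylbenzoyl)oxy]-2-hydroxy-6-propylbenzoate | CCCc1cc(OC)cc(OC)c1C(=O)Oc1c(OCc2ccccc2)cc(CCC)c(C(=O)OCc2ccccc2)c1O
F5 | step 3 | [bis(2,4-dimethoxy-6-propylbenzoyloxy)-λ3-iodanyl]benzene | CCCc1cc(OC)cc(OC)c1C(=O)OI(OC(=O)c1c(CCC)cc(OC)cc1OC)c1ccccc1
F6 | step 1 | 2,4-dihydroxy-6-propylbenzaldehyde | CCCc1cc(O)cc(O)c1C=O
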